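J does not last. Z goes to J, first by reaction with the initiator L, which makes the living end D, then by reaction with D itself. J goes on to Q, and a side step J ⇌ G stands beside these.

in all of them: L 0.36 mM
- maple: Z 0.0067 M; temperature −10 °C; run made earlier
- elm: Z 0.015 M; temperature 10 °C; run made earlier
- Monday's: Z 0.010 M; temperature 25 °C; time 10 min
- Friday's: Z 0.010 M; temperature 10 °C; time 10 min
- Tuesday's: Z 0.010 M; temperature −5 °C; time 10 min

- maple (time / min: J / %, Z / %): 8.00: 45.1, 20.4; 25.0: 6.6, 0; 30.0: 3.7, 0.2; 60.0: 0.4, 0.4
- elm (time / min: J / %, Z / %): 3.00: 9.6, 3.8; 8.00: 0.1, 0.7; 12.0: 0, 0; 20.0: 0, 0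

(readings scatter by 0.5 percentage points)

- the flask that comes out highest in amount of J, in percent of the Z charged, or "all alike" when all lie within 1.5 percentage points (Monday's / Friday's / Tuesday's / all alike)
- J at the end, in percent of the Z charged, Monday's
- J at the end, in percent of the Z charged, Friday's
- J at the end, in percent of the Z charged, Tuesday's

- reactions considered so far: J -> Q; Z + D -> J + D; Z + L -> D + J; J <-> G

**Main step.** Taken as pseudo-first-order at steady cD, cZ gives kZ = 0.199 /min in the maple run and 1.09 /min in the elm run. Tuesday's −5 °C lies a quarter of the way from maple to elm, so interpolating ln k gives 0.304 /min. This step by itself is reckoned to put 95.2% of the charge into J in Tuesday's at 10 min.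

**J loss added.** The maple tail gives kJ = 0.116 /min. The zero of the scale is the symmetric case, kJ = kZ = k, where J is kt·exp(−kt) of the charge. For neighbouring constants, J ≈ kZ·t·exp(−(kZ+kJ)t/2). The elm reading at 3.00 min then gives kJ = 1.26 /min, and the same interpolation gives 0.210 /min for Tuesday's.

**Crossing ratio.** Tuesday's at 10 min stands at m = 0.297, where m, the rate at which J is made over the rate at which it is lost, is kZ·cZ/(kJ·cJ), here reckoned as exp(−(kZ−kJ)t/2)/(kJ·t). J peaks at m = 1, so Tuesday's is reckoned past its peak at 10 min, with J at 23.2%. Friday's, at elm's constants, reckons to 0.00851%, far less than Tuesday's, and Monday's, hotter than Friday's, is put near zero as well.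

**The rest.** In Tuesday's the step with L, one Z for each L, can use at most 3.60% of the Z charged. The late readings, 0.4% in maple and 0% in elm, show no stock returning from G beyond the scatter. The reckoning for Tuesday's stays at 23.2%.

**Forecast.** The forecast named Tuesday's with 21% (14% to 28%), a little less than the reckoning here, with 0.05% for Friday's and 0% for Monday's, since “J is essentially gone by 10 min”.

**Result.** Tuesday's comes out highest at 18.9%, with Friday's at 0.0179% and Monday's at 0.0126%.

    J → Q (k = 0.0930 /s, Ea = 68.0 kJ/mol)
    Z + D → J + D, rate k2*[D]*[Z] (k = 130 /M/s, Ea = 41.0 kJ/mol)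
    Z + L → D + J (k = 14.0 /M/s, Ea = 50.0 kJ/mol)
    J ⇌ G (K = 1.50, k = 0.00180 /s, Ea = 93.0 kJ/mol, ΔH = 6.00 kJ/mol)
    (constants at 25 °C)

**Second flask.** In Tuesday's the ratio is 1.91 at 2.60 min and 0.208 at 10.0 min, against 0.297 reckoned, while G holds 0.486%, its relaxation half-life of 3.80 h being long against 10 min. Stopped at 2.5 min, the same flask reckons to m = 1.69, above 1, with J still climbing at 40.0%. The flask stopped there holds 36.4% J beside 51.9% Z.

(The earlier runs and the new flask stem from a simulated flask on assumed constants; scatter was added.)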